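Retrosynthetic overview
1. Rings A (phloroglucinol-type arene) and B (catechol) are bought as arenes; ring C (the pyranone) is made last by closing the C4–C4a bond, with C4 carried as the oxygen-bearing carbon of a siloxyalkyne hung on ring A through O1, C2 and C3 (ketenium-ion Friedel–Crafts closure, then loss of all five silyl groups in the same flask).
2. Enabling feature: in ring A, C4a is the only unsubstituted carbon ortho to O1 (C8 carries the side chain); it lies between the oxygen-bearing carbons C8a and C5 and para to the methoxy-bearing C7, so it is the most nucleophilic arene carbon and stands in a 1,6-relationship to C4.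
3. C2–O1 and the 2S centre come from a Mitsunobu inversion of a ring-B alkynyl carbinol made by catalytic asymmetric alkynylation; no enolisable carbonyl exists before the last step, so retro-oxa-Michael loss of C2 cannot occur on the way.
4. The C8 side chain is put on by 1,4-addition of a Z alkenylmagnesium reagent (Z geometry from anti-carbomagnesiation of propargyl alcohol) to a ring-A ortho-quinone methide, which also frees the O1 phenol.
5. Order: side-chain reagent and ring-A phenol (steps 1–6), ring-B carbinol (steps 7–8), union and ynol ether (steps 9–11), ring C (step 12).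

Key step: step 12

Assumption: 2,4-dihydroxy-6-methoxybenzaldehyde is taken as commercial, and the facial sense of the step 8 catalyst is assigned by analogy with zinc–ProPhenol alkyne additions to related aldehydes, to be confirmed by MTPA ester analysis (the enantiomeric ligand is equally available).
Abbreviations: TBS = tert-butyldimethylsilyl; TIPS = triisopropylsilyl; Boc = tert-butoxycarbonyl; DIAD = diisopropyl azodicarboxylate; HNTf2 = bis(trifluoromethanesulfonyl)imide.

Step 1
Reactants: 1 prop-2-yn-1-ol (propargyl alcohol)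
Product: 3 (2Z)-3-iodo-2-methylprop-2-en-1-ol, via alkenylmagnesium alkoxide 2 (not isolated)
Conditions: MeMgBr (2.5 equiv), copper iodide CuI (10 mol%), THF, −10 °C → rt; then I2, THF, −10 °C
Reagents that add atoms: methylmagnesium bromide (C[Mg]Br); iodine (II)
Why: Copper-catalysed anti-carbomagnesiation of the propargylic alkoxide puts the methyl group on C2 and the magnesium on C3 on the side of the chelating CH2O group (intermediate 2), and iodinolysis with retention should give the Z vinyl iodide with iodine and CH2OH cis.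

Step 2
Reactants: 3 (2Z)-3-iodo-2-methylprop-2-en-1-ol
Product: 4 tert-butyl{[(2Z)-3-iodo-2-methylprop-2-en-1-yl]oxy}dimethylsilane
Conditions: TBSCl, imidazole, CH2Cl2, 0 °C → rt
Reagents that add atoms: tert-butyldimethylsilyl chloride (CC(C)(C)[Si](C)(C)Cl)
Why: Silyl ether formation masks the primary alcohol for the organomagnesium step and leaves the vinyl iodide geometry untouched.

Step 3
Reactants: 5 2,4-dihydroxy-6-methoxybenzaldehyde
Product: 6 4-[(TBS)oxy]-2-hydroxy-6-methoxybenzaldehyde
Conditions: TBSCl (1.05 equiv), imidazole, CH2Cl2, −10 → 0 °C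
Reagents that add atoms: tert-butyldimethylsilyl chloride (CC(C)(C)[Si](C)(C)Cl)
Why: Selective silylation should go to O4 because the 2-OH is held in a hydrogen bond to the formyl oxygen while the 4-OH is the more acidic and unhindered phenol.

Step 4
Reactants: 6 4-[(TBS)oxy]-2-hydroxy-6-methoxybenzaldehyde
Product: 7 tert-butyl 5-[(TBS)oxy]-2-formyl-3-methoxyphenyl carbonate
Conditions: Boc2O (1.2 equiv), DMAP (5 mol%), i-Pr2NEt, THF, 0 °C → rt
Reagents that add atoms: di-tert-butyl dicarbonate (CC(C)(C)OC(=O)OC(=O)OC(C)(C)C)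
Why: DMAP-catalysed carbonate formation on the chelated phenol installs the O-Boc group that later triggers release of the ortho-quinone methide.

Step 5
Reactants: 7 tert-butyl 5-[(TBS)oxy]-2-formyl-3-methoxyphenyl carbonate
Product: 8 tert-butyl 5-[(TBS)oxy]-2-(hydroxymethyl)-3-methoxyphenyl carbonate
Conditions: BH3·THF, THF, −10 → 0 °C; MeOH, then pH 7 buffer
Reagents that add atoms: none
Why: Borane reduction of the aldehyde runs through a neutral alkoxyborane, so no free alkoxide is formed that could start carbonate migration before step 6.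

Step 6
Reactants: 4 tert-butyl{[(2Z)-3-iodo-2-methylprop-2-en-1-yl]oxy}dimethylsilane; 8 tert-butyl 5-[(TBS)oxy]-2-(hydroxymethyl)-3-methoxyphenyl carbonate
Product: 11 5-[(TBS)oxy]-2-[(2Z)-4-[(TBS)oxy]-3-methylbut-2-en-1-yl]-3-methoxyphenol, via alkenylmagnesium chloride 9 (not isolated), via ortho-quinone methide 10 (not isolated)
Conditions: 4 (1.3 equiv), i-PrMgCl·LiCl, THF, 0 → 25 °C; 8, MeMgCl (1.0 equiv), THF, −78 °C; combine at −78 °C → rt; aqueous NH4Cl
Reagents that add atoms: none
Why: Iodine–magnesium exchange with retention gives the Z alkenyl Grignard reagent 9, and deprotonation of 8 starts the known anionic cascade of carbonate transfer and beta-elimination to ortho-quinone methide 10, whose exocyclic carbon takes up the alkenyl group in a 1,4-addition that restores the arene and keeps the Z geometry.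

Step 7
Reactants: 12 3,4-dihydroxybenzaldehyde
Product: 13 3,4-bis[(TBS)oxy]benzaldehyde
Conditions: TBSCl (2.3 equiv), imidazole, DMF, rt
Reagents that add atoms: tert-butyldimethylsilyl chloride (CC(C)(C)[Si](C)(C)Cl)
Why: Double silyl ether formation gives fluoride-labile catechol protection that should survive the organozinc, Mitsunobu and organolithium steps.

Step 8
Reactants: 13 3,4-bis[(TBS)oxy]benzaldehyde; 14 ethynyltrimethylsilane
Product: 16 (1S)-1-{3,4-bis[(TBS)oxy]phenyl}-3-(trimethylsilyl)prop-2-yn-1-ol, via alkynyl(methyl)zinc 15 (not isolated)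
Conditions: Me2Zn (3 equiv), (R,R)-ProPhenol (10 mol%), Ph3P=O (20 mol%), toluene, 0 → 4 °C
Reagents that add atoms: none
Why: Catalytic asymmetric alkynylation with the dinuclear zinc–ProPhenol complex should deliver the alkynyl group of 15 to the Re face of the aldehyde, which sets the carbinol centre (S by the CIP rules because the silylalkynyl group outranks the aryl group) with the arrangement that Mitsunobu inversion turns into 2S.

Step 9
Reactants: 11 5-[(TBS)oxy]-2-[(2Z)-4-[(TBS)oxy]-3-methylbut-2-en-1-yl]-3-methoxyphenol; 16 (1S)-1-{3,4-bis[(TBS)oxy]phenyl}-3-(trimethylsilyl)prop-2-yn-1-ol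
Product: 17 1-{[(1R)-1-{3,4-bis[(TBS)oxy]phenyl}-3-(trimethylsilyl)prop-2-yn-1-yl]oxy}-5-[(TBS)oxy]-3-methoxy-2-[(2Z)-4-[(TBS)oxy]-3-methylbut-2-en-1-yl]benzene
Conditions: PPh3 (1.5 equiv), DIAD (1.5 equiv), toluene, −20 °C → rt
Reagents that add atoms: none
Why: In this Mitsunobu etherification the phenol oxygen displaces the alkoxyphosphonium group in an SN2 reaction with inversion, which fixes the future C2 in the spatial arrangement of the 2S target (R by the CIP rules while the silylalkynyl group is present), and the C-silyl group blocks SN2′ attack at the alkyne terminus.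

Step 10
Reactants: 17 the C-silylated propargylic aryl ether
Product: 18 1-{[(1S)-1-{3,4-bis[(TBS)oxy]phenyl}prop-2-yn-1-yl]oxy}-5-[(TBS)oxy]-3-methoxy-2-[(2Z)-4-[(TBS)oxy]-3-methylbut-2-en-1-yl]benzene
Conditions: AgNO3 (10 mol%), acetone/H2O/CH2Cl2, rt, dark
Reagents that add atoms: none
Why: Silver-catalysed protodesilylation of the alkynylsilane runs through a silver acetylide and should leave the aryl and allyl TBS ethers and the stereocentre untouched.

Step 11
Reactants: 18 the terminal propargylic aryl ether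
Product: 21 1-{[(1R)-1-{3,4-bis[(TBS)oxy]phenyl}-3-[(triisopropylsilyl)oxy]prop-2-yn-1-yl]oxy}-5-[(TBS)oxy]-3-methoxy-2-[(2Z)-4-[(TBS)oxy]-3-methylbut-2-en-1-yl]benzene, via lithium acetylide 19 (not isolated), via lithium ynolate 20 (not isolated)
Conditions: n-BuLi (1.0 equiv), THF, −78 °C; LiOOt-Bu (from t-BuOOH and LiN(SiMe3)2, 1.1 equiv), −78 → 0 °C; TIPSOTf (1.3 equiv), −78 → 0 °C
Reagents that add atoms: lithium tert-butyl peroxide ([Li+].CC(C)(C)O[O-]); triisopropylsilyl trifluoromethanesulfonate (CC(C)[Si](C(C)C)(C(C)C)OS(=O)(=O)C(F)(F)F)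
Why: Oxidation of lithium acetylide 19 by the lithium alkyl peroxide gives ynolate 20, which the bulky silyl triflate should trap on oxygen to give the siloxyalkyne, while the negative charge of the acetylide guards the C2 proton against a second deprotonation so that the stereocentre is kept.

Step 12
Reactants: 21 the siloxyalkyne
Product: 23 (2S)-2-(3,4-dihydroxyphenyl)-5-hydroxy-8-[(2Z)-4-hydroxy-3-methylbut-2-en-1-yl]-7-methoxy-2,3-dihydro-4H-chromen-4-one, via 4-silyloxy-2H-chromene 22 (not isolated)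
Conditions: HNTf2 (10 mol%), CH2Cl2, −78 → −40 °C, dark; then Bu4NF/AcOH (1:1, excess), THF, 0 °C → rt
Reagents that add atoms: none
Why: Proposed new method: the acid protonates C3 of the siloxyalkyne to give a linear silyl ketenium ion at C4, C4a of ring A attacks it in a 6-endo-dig Friedel–Crafts closure of ring C, loss of the C4a proton returns the acid and leaves enol silane 22, and buffered fluoride then frees the C4 ketone and the four hydroxyl groups. The closest known reaction types are the HNTf2-promoted carbocyclisation of arene-tethered siloxyalkynes to tetralone enol silanes through an all-carbon tether and the 6-endo hydroarylation of aryl propargyl ethers to 2H-chromenes; an O1-tethered siloxyalkyne with a propargylic stereocentre has not been closed in this way. No new stereocentre is formed, and C2 should keep its configuration because neither its C–H nor its C–O1 bond takes part and no enolisable C4 carbonyl exists before the buffered fluoride stage, which rules out retro-oxa-Michael opening. Site selectivity rests on ring A: C4a is the only free carbon ortho to O1 and is activated by O1, the C5 silyloxy group and the C7 methoxy group, whereas ring B could close only a strained five-membered ring and the side-chain alkene only an eight-membered one. The chemoselectivity needed is C3 protonation ahead of ionisation of the propargylic C2–O1 bond, which the high carbon basicity of the ynol ether, the catalytic amount of acid and the low temperature should secure.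

Compound list
1 | prop-2-yn-1-ol | C#CCO | starting material
2 | magnesium alkoxide of (2Z)-3-(bromomagnesio)-2-methylprop-2-en-1-ol (chelated alkenylmagnesium alkoxide) | Br[Mg]/C=C(/C)CO[Mg]Br | intermediate
3 | (2Z)-3-iodo-2-methylprop-2-en-1-ol | I/C=C(/C)CO | intermediate
4 | tert-butyl{[(2Z)-3-iodo-2-methylprop-2-en-1-yl]oxy}dimethylsilane | I/C=C(/C)CO[Si](C)(C)C(C)(C)C | intermediate
5 | 2,4-dihydroxy-6-methoxybenzaldehyde | COc1cc(O)cc(O)c1C=O | starting material
6 | 4-[(TBS)oxy]-2-hydroxy-6-methoxybenzaldehyde | COc1cc(O[Si](C)(C)C(C)(C)C)cc(O)c1C=O | intermediate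
7 | tert-butyl 5-[(TBS)oxy]-2-formyl-3-methoxyphenyl carbonate | COc1cc(O[Si](C)(C)C(C)(C)C)cc(OC(=O)OC(C)(C)C)c1C=O | intermediate
8 | tert-butyl 5-[(TBS)oxy]-2-(hydroxymethyl)-3-methoxyphenyl carbonate | COc1cc(O[Si](C)(C)C(C)(C)C)cc(OC(=O)OC(C)(C)C)c1CO | intermediate
9 | [(1Z)-3-[(TBS)oxy]-2-methylprop-1-en-1-yl]magnesium chloride (LiCl complex) | Cl[Mg]/C=C(/C)CO[Si](C)(C)C(C)(C)C | intermediate
10 | 3-[(TBS)oxy]-5-methoxy-6-methylidenecyclohexa-2,4-dien-1-one (ortho-quinone methide) | C=C1C(OC)=CC(O[Si](C)(C)C(C)(C)C)=CC1=O | intermediate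
11 | 5-[(TBS)oxy]-2-[(2Z)-4-[(TBS)oxy]-3-methylbut-2-en-1-yl]-3-methoxyphenol | COc1cc(O[Si](C)(C)C(C)(C)C)cc(O)c1C/C=C(/C)CO[Si](C)(C)C(C)(C)C | intermediate
12 | 3,4-dihydroxybenzaldehyde | O=Cc1ccc(O)c(O)c1 | starting material
13 | 3,4-bis[(TBS)oxy]benzaldehyde | O=Cc1ccc(O[Si](C)(C)C(C)(C)C)c(O[Si](C)(C)C(C)(C)C)c1 | intermediate
14 | ethynyltrimethylsilane | C#C[Si](C)(C)C | starting material
15 | methyl[(trimethylsilyl)ethynyl]zinc | C[Zn]C#C[Si](C)(C)C | intermediate
16 | (1S)-1-{3,4-bis[(TBS)oxy]phenyl}-3-(trimethylsilyl)prop-2-yn-1-ol | C[Si](C)(C)C#C[C@@H](O)c1ccc(O[Si](C)(C)C(C)(C)C)c(O[Si](C)(C)C(C)(C)C)c1 | intermediate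
17 | 1-{[(1R)-1-{3,4-bis[(TBS)oxy]phenyl}-3-(trimethylsilyl)prop-2-yn-1-yl]oxy}-5-[(TBS)oxy]-3-methoxy-2-[(2Z)-4-[(TBS)oxy]-3-methylbut-2-en-1-yl]benzene (R by CIP because the silylalkynyl group outranks the aryl group; spatial arrangement of the 2S target) | COc1cc(O[Si](C)(C)C(C)(C)C)cc(c1C/C=C(/C)CO[Si](C)(C)C(C)(C)C)O[C@H](c1ccc(O[Si](C)(C)C(C)(C)C)c(O[Si](C)(C)C(C)(C)C)c1)C#C[Si](C)(C)C | intermediate
18 | 1-{[(1S)-1-{3,4-bis[(TBS)oxy]phenyl}prop-2-yn-1-yl]oxy}-5-[(TBS)oxy]-3-methoxy-2-[(2Z)-4-[(TBS)oxy]-3-methylbut-2-en-1-yl]benzene | COc1cc(O[Si](C)(C)C(C)(C)C)cc(c1C/C=C(/C)CO[Si](C)(C)C(C)(C)C)O[C@H](c1ccc(O[Si](C)(C)C(C)(C)C)c(O[Si](C)(C)C(C)(C)C)c1)C#C | intermediate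
19 | lithium acetylide of 18 (configuration at the ether carbon unchanged) | COc1cc(O[Si](C)(C)C(C)(C)C)cc(c1C/C=C(/C)CO[Si](C)(C)C(C)(C)C)O[C@H](c1ccc(O[Si](C)(C)C(C)(C)C)c(O[Si](C)(C)C(C)(C)C)c1)C#C[Li] | intermediate
20 | lithium ynolate formed from 19 (configuration at the ether carbon unchanged) | COc1cc(O[Si](C)(C)C(C)(C)C)cc(c1C/C=C(/C)CO[Si](C)(C)C(C)(C)C)O[C@H](c1ccc(O[Si](C)(C)C(C)(C)C)c(O[Si](C)(C)C(C)(C)C)c1)C#CO[Li] | intermediate
21 | 1-{[(1R)-1-{3,4-bis[(TBS)oxy]phenyl}-3-[(triisopropylsilyl)oxy]prop-2-yn-1-yl]oxy}-5-[(TBS)oxy]-3-methoxy-2-[(2Z)-4-[(TBS)oxy]-3-methylbut-2-en-1-yl]benzene (R by CIP because the siloxyalkynyl group outranks the aryl group; same spatial arrangement as 18) | COc1cc(O[Si](C)(C)C(C)(C)C)cc(c1C/C=C(/C)CO[Si](C)(C)C(C)(C)C)O[C@H](c1ccc(O[Si](C)(C)C(C)(C)C)c(O[Si](C)(C)C(C)(C)C)c1)C#CO[Si](C(C)C)(C(C)C)C(C)C | intermediate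
22 | (2S)-2-{3,4-bis[(TBS)oxy]phenyl}-5-[(TBS)oxy]-7-methoxy-8-[(2Z)-4-[(TBS)oxy]-3-methylbut-2-en-1-yl]-4-[(triisopropylsilyl)oxy]-2H-chromene | COc1cc(O[Si](C)(C)C(C)(C)C)c2c(c1C/C=C(/C)CO[Si](C)(C)C(C)(C)C)O[C@H](c1ccc(O[Si](C)(C)C(C)(C)C)c(O[Si](C)(C)C(C)(C)C)c1)C=C2O[Si](C(C)C)(C(C)C)C(C)C | intermediate
23 | (2S)-2-(3,4-dihydroxyphenyl)-5-hydroxy-8-[(2Z)-4-hydroxy-3-methylbut-2-en-1-yl]-7-methoxy-2,3-dihydro-4H-chromen-4-one | COc1cc(O)c2c(c1C/C=C(/C)CO)O[C@H](c1ccc(O)c(O)c1)CC2=O | target

Total step count: 12.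
Longest linear sequence: 8 steps (5 → 6 → 7 → 8 → 11 → 17 → 18 → 21 → 23; steps 3, 4, 5, 6, 9, 10, 11 and 12).

Steps most likely to fail

Step 12 (proposed new method). What may go wrong: heterolysis of the propargylic C2–O1 bond under the strong acid in place of C3 protonation, which would strip the aryl ether, or erosion of the C2 configuration through reversible electrocyclic opening of the 2H-chromene. The fallback uses known chemistry, sets out from 18 (so it does not depend on step 11 either) and comes back to the route at 23. Anti-Markovnikov hydroboration of the terminal alkyne with Cy2BH (THF, 0 °C; the trisubstituted side-chain alkene reacts far more slowly) and oxidation of the alkenylborane with Me3NO under neutral conditions should give (3S)-3-{3,4-bis[(TBS)oxy]phenyl}-3-{5-[(TBS)oxy]-2-[(2Z)-4-[(TBS)oxy]-3-methylbut-2-en-1-yl]-3-methoxyphenoxy}propanal F1, which is used at once. Pinnick oxidation (NaClO2, NaH2PO4, 2-methylbut-2-ene, t-BuOH/H2O) should give the corresponding (3S)-propanoic acid F2. Trifluoroacetic anhydride (CH2Cl2, 0 °C) turns F2 into the mixed anhydride, which acylates C4a in the classical intramolecular Friedel–Crafts closure to the tetrasilyl flavanone (2S)-2-{3,4-bis[(TBS)oxy]phenyl}-5-[(TBS)oxy]-7-methoxy-8-[(2Z)-4-[(TBS)oxy]-3-methylbut-2-en-1-yl]-2,3-dihydro-4H-chromen-4-one F3. Bu4NF/AcOH in THF then removes the four TBS groups to give 23.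

Step 9. What may go wrong: ionisation of the alkoxyphosphonium intermediate of this electron-rich benzylic and propargylic carbinol, which would erode the enantiomeric purity and let the cation alkylate ring A at carbon. The fallback sets out from 13 and comes back at 18, so steps 8 to 10 are not needed. Ethynylmagnesium bromide (THF, 0 °C) adds to 13 to give racemic 1-{3,4-bis[(TBS)oxy]phenyl}prop-2-yn-1-ol F4, and pentafluorobenzoyl chloride/Et3N converts it into 1-{3,4-bis[(TBS)oxy]phenyl}prop-2-yn-1-yl pentafluorobenzoate F5. Copper-catalysed enantioselective propargylic etherification of F5 with phenol 11 [(CuOTf)2·C6H6, chiral pybox ligand, i-Pr2NEt, 0 °C] runs through a copper allenylidene and takes its stereocontrol from the ligand and not from an SN2 inversion; with the ligand enantiomer chosen for the S ether it should give 18 directly.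

Step 6. What may go wrong: self-condensation of the donor-stabilised ortho-quinone methide before the alkenylmagnesium reagent adds, or partial loss of the Z geometry of the alkenyl nucleophile. The fallback reverses the polarity of the coupling, sets out from 8 and 4 and comes back at 11. MsCl, LiCl and 2,4,6-collidine in DMF at 0 °C should turn 8 into tert-butyl 5-[(TBS)oxy]-2-(chloromethyl)-3-methoxyphenyl carbonate F6 without forming an alkoxide. Zinc dust and LiCl in THF insert to give the benzylzinc chloride {2-[(tert-butoxycarbonyl)oxy]-4-[(TBS)oxy]-6-methoxybenzyl}zinc chloride F7. Negishi coupling of F7 with vinyl iodide 4 [Pd(PPh3)4, THF, 25 °C], which retains the alkene geometry, should give tert-butyl 5-[(TBS)oxy]-2-[(2Z)-4-[(TBS)oxy]-3-methylbut-2-en-1-yl]-3-methoxyphenyl carbonate F8, and piperidine in CH2Cl2 cleaves the aryl carbonate to give 11.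

Further compounds
F1 | step 12 | (3S)-3-{3,4-bis[(TBS)oxy]phenyl}-3-{5-[(TBS)oxy]-2-[(2Z)-4-[(TBS)oxy]-3-methylbut-2-en-1-yl]-3-methoxyphenoxy}propanal | COc1cc(O[Si](C)(C)C(C)(C)C)cc(c1C/C=C(/C)CO[Si](C)(C)C(C)(C)C)O[C@H](c1ccc(O[Si](C)(C)C(C)(C)C)c(O[Si](C)(C)C(C)(C)C)c1)CC=O
F2 | step 12 | (3S)-3-{3,4-bis[(TBS)oxy]phenyl}-3-{5-[(TBS)oxy]-2-[(2Z)-4-[(TBS)oxy]-3-methylbut-2-en-1-yl]-3-methoxyphenoxy}propanoic acid | COc1cc(O[Si](C)(C)C(C)(C)C)cc(c1C/C=C(/C)CO[Si](C)(C)C(C)(C)C)O[C@H](c1ccc(O[Si](C)(C)C(C)(C)C)c(O[Si](C)(C)C(C)(C)C)c1)CC(=O)O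
F3 | step 12 | (2S)-2-{3,4-bis[(TBS)oxy]phenyl}-5-[(TBS)oxy]-7-methoxy-8-[(2Z)-4-[(TBS)oxy]-3-methylbut-2-en-1-yl]-2,3-dihydro-4H-chromen-4-one | COc1cc(O[Si](C)(C)C(C)(C)C)c2c(c1C/C=C(/C)CO[Si](C)(C)C(C)(C)C)O[C@H](c1ccc(O[Si](C)(C)C(C)(C)C)c(O[Si](C)(C)C(C)(C)C)c1)CC2=O
F4 | step 9 | racemic 1-{3,4-bis[(TBS)oxy]phenyl}prop-2-yn-1-ol | C#CC(O)c1ccc(O[Si](C)(C)C(C)(C)C)c(O[Si](C)(C)C(C)(C)C)c1
F5 | step 9 | racemic 1-{3,4-bis[(TBS)oxy]phenyl}prop-2-yn-1-yl pentafluorobenzoate | C#CC(OC(=O)c1c(F)c(F)c(F)c(F)c1F)c1ccc(O[Si](C)(C)C(C)(C)C)c(O[Si](C)(C)C(C)(C)C)c1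
F6 | step 6 | tert-butyl 5-[(TBS)oxy]-2-(chloromethyl)-3-methoxyphenyl carbonate | COc1cc(O[Si](C)(C)C(C)(C)C)cc(OC(=O)OC(C)(C)C)c1CCl
F7 | step 6 | {2-[(tert-butoxycarbonyl)oxy]-4-[(TBS)oxy]-6-methoxybenzyl}zinc chloride | COc1cc(O[Si](C)(C)C(C)(C)C)cc(OC(=O)OC(C)(C)C)c1C[Zn]Cl
F8 | step 6 | tert-butyl 5-[(TBS)oxy]-2-[(2Z)-4-[(TBS)oxy]-3-methylbut-2-en-1-yl]-3-methoxyphenyl carbonate | COc1cc(O[Si](C)(C)C(C)(C)C)cc(OC(=O)OC(C)(C)C)c1C/C=C(/C)CO[Si](C)(C)C(C)(C)C
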